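## Structural features

The target is an unsymmetrical diaryl ether. Ring A (a1 carries arm A, a3 and a4 carry hydroxyls, a5 carries the ether oxygen) is joined through one oxygen to ring B (b1 ether oxygen, b2 hydroxyl, b3 arm B). Each arm is a (6E)-3,7,11-trimethyldodeca-1,6,10-trien-3-yl ("nerolidyl") group bonded through C3. C3 is an all-carbon quaternary benzylic carbon bearing a methyl group, a vinyl group (C1=C2) and the chain C4–C12 with one 6E trisubstituted alkene and a terminal isopropylidene. The only stereocentres are the two C3 atoms, 3R in arm A and 3S in arm B. They are not adjacent: they lie eight bonds apart across the ether bridge, so neither can direct the other and each must be set by a reagent. The fragile groups are the two catechol units (air and base oxidise them to quinones) and the six alkenes (acid starts cation–olefin cyclisation; peracids, ozone and hydrogenation are excluded). The real difficulty is to build two acyclic aryl-bearing quaternary carbons whose two alkyl substituents, methyl and the chain CH2, differ very little, and then to join two catechols through a single oxygen. In ring B the arm on b3 is ortho to the b2 oxygen, which has an oxygen neighbour on b1. This is the pattern left by an ortho aromatic Claisen rearrangement of a b2 O-farnesyl ether, and the b1 hydroxyl is free to hold a chiral boron atom; the key step exploits this. In ring A, a4 lies between two oxygen-bearing carbons and para to the arm, so it can carry a formyl group that activates a3 and a5 and is exchanged for hydroxyl at the end.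

## Logic of the disconnections

**16 back to 14.** The a4–O bond is exchanged for an a4–C(formyl) bond, with 15 as the transient link. A formyl group on a4 is the one substituent that first activates a3 and a5 towards nucleophiles and then becomes the hydroxyl. The gain is that the oxidation-prone trioxygenated ring appears only in the last operation. The forward step must oxidise an aldehyde beside six alkenes and free phenols, which calls for a nucleophilic peroxide and the a3 hydroxyl ortho to the formyl group.

**14 back to 13.** The a3–O bond is cut and a3 carries fluorine. Oxygen is kept off a3 until the diaryl ether exists, because an a3 phenoxide would shut down substitution at a5. The forward step needs an oxygen nucleophile to attack the C–F carbon and not the formyl carbon or a5.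

**13 back to 6 and 12.** The O(b1)–a5 bond is cut. This is the convergent cut: two halves of equal size, each with one stereocentre and one arm. The two fluorines of 12 are equivalent, so ring A poses no regiochemical question. The forward step must choose the b1 oxygen of 6 over b2 and stop after one substitution.

**6 back to 3 (key disconnection).** The b3–C3 bond of arm B is cut and the allyl unit is returned to the b2 oxygen with transposition; 5 and 4 are the boron-bound forms on the way. The cut removes the quaternary stereocentre and the whole C15 arm in one stroke and leaves an achiral ether. The forward step must be a concerted, face-selective [3,3] shift to b3 at a temperature low enough that the allylic C–O bond does not ionise.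

**3 back to 1 and 2.** The O(b2)–C1 bond is cut. Both pieces are commercial and 2 already has the pure 2E geometry on which the stereochemical outcome depends. The forward step must stop at mono-alkylation and stay on oxygen.

**12 back to 10.** The a4–C(formyl) bond is cut, with 11 as the carbanion. A free aldehyde flanked by two fluorines would not survive the alkoxide and aryl-copper species of the preceding coupling, so it is introduced afterwards. The a4 hydrogen of 10 sits between two fluorines and is by far the most acidic C–H. The forward step must be run cold enough that 11 does not lose LiF.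

**10 back to 8 and 9.** The a1–C3 bond of arm A is cut with allyl transposition. This removes the second quaternary stereocentre and again takes all fifteen arm carbons from one terpene unit. The forward catalyst must deliver the aryl group to C3 and not C1, and to one face of an alkene whose C3 bears methyl and a CH2 chain.

**8 back to 7.** The O–P bond is cut. The phosphate is the leaving group for the copper step; 7 is the commercial (2E,6E) alcohol.

## Other disconnections considered

**Alternative 1:** The cut is the C3–C4 bond of arm B, with the b2 oxygen and the future vinyl carbon C2 tied together as a lactone.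

- Forward key step: the racemic benzofuranone A2 is deprotonated under solid–liquid phase-transfer conditions to its planar aromatic enolate. A chiral spirobinaphthyl ammonium cation escorts it to homogeranyl iodide A3, and C-alkylation would give A1. Reduction of the lactone carbonyl to the aldehyde level, methylenation and desilylation would then lead on to 6.
- In favour: the chiral controller is catalytic, which is better than the stoichiometric boron reagent of step 2. No Lewis acid meets an allylic ether or a polyene, which is also better. A racemic substrate is used stereoconvergently.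
- Against: A3 is an unactivated primary alkyl iodide, the electrophile class for which ion-pair alkylation is slowest and for which racemic background reaction and O-alkylation are most likely to intrude. The enolate carries a methyl and not an aryl group on the reacting carbon and is less stabilised. A3 must be made separately, whereas the chosen plan takes the whole arm from 2. Three more operations follow A1.
- Comparison on structure: b1 and b2 are told apart from the start in A1. This is only equal in value to the chosen plan, because once the lactone is opened it is again b2 that is free and b1 that is masked, so the steric bias of step 6 is still needed.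
- Comparison on mechanism: a loosely organised ion pair replaces the ordered chair of a sigmatropic shift. Both plans are on equally uncertain ground for a quaternary centre with two similar alkyl groups.
- Comparison on step economy: the chosen plan reaches 6 in two steps, the alternative in several times as many.

**Alternative 2:** The cuts are the a2–a3 and a5–a6 bonds. Ring A is divided into the three-carbon vinamidinium salt A5 (a6, a1, a2 with arm A) and the three-carbon ketone A6 (a3, a4, a5 with their oxygens and ring B).

- Forward key step: KOtBu generates enolates at both α-methylenes of A6, which add to the two iminium termini of A5. Loss of two HNMe2 and aromatisation close ring A and would give A4 with the a4 hydroxyl free.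
- In favour: convergence is maximal. The oxygen pattern of ring A and the position of the ether oxygen are written into A6, so neither substitution regiochemistry nor a peroxide step is needed; this is better than steps 6 to 8 of the chosen plan. The ether bond is made as a simple alkyl aryl ether.
- Against: the key step creates no stereocentre, so both quaternary carbons must still be made by other means. Arm A must then be carried into a vinamidinium salt whose central carbon bears a quaternary substituent. The usual access to such salts, Vilsmeier-type double formylation with hot POCl3–DMF, is expected to hydrochlorinate or cyclise the trisubstituted alkenes, and the neopentyl position resists it. Both MOM groups need acid to leave, on a bis-polyene.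
- Comparison on structure: better convergence and an unambiguous oxygen pattern; the alternative is better.
- Comparison on mechanism: a condensation without stereochemical content stands against a stereo-defining pericyclic step; the chosen plan is better.
- Comparison on step economy: the count rises well above eight, because each arm still needs its own asymmetric step plus the conversion into A5 or A6.

**Alternative 3:** The cut is the C3–C4 bond of arm A, with boron standing where the vinyl group will be.

- Forward key step: the carbamate A8 is lithiated at the benzylic carbon with s-BuLi at −78 °C. The benzyllithium captures the boronate A9, and the ate complex undergoes 1,2-migration of the homogeranyl group with loss of carbamate to give A7. A Zweifel-type vinylation and removal of three MOM groups would finish.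
- In favour: the configuration of C3 is transferred from the secondary carbamate and not induced, and a reliable asymmetric carbonyl reduction can set that carbamate. In predictability this is better than step 4, where a catalyst must tell methyl from a CH2 chain.
- Against: the step comes late, on a substrate that already holds arm B and three MOM ethers. MOM groups direct ortho-lithiation and the electron-rich ring lowers benzylic acidity, so the base may go astray. Hindered, electron-rich ate complexes migrate slowly and can revert, which erodes stereochemical purity. The vinylation needs iodine beside four trisubstituted alkenes. The triple MOM removal needs acid. A9 is a further separate fragment.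
- Comparison on structure: linear where the chosen plan is convergent; the chosen plan is better.
- Comparison on mechanism: a stereospecific 1,2-metallate shift; the alternative is better in principle and equal in practical risk on this substrate.
- Comparison on step economy: reduction, carbamoylation, borylation, vinylation and deprotection come on top of the diaryl ether assembly, roughly doubling the length.

Key step: step 2

**Remarks before the steps**

- Names: nerolidyl = (6E)-3,7,11-trimethyldodeca-1,6,10-trien-3-yl; farnesyl = (2E,6E)-3,7,11-trimethyldodeca-2,6,10-trien-1-yl; homogeranyl = (3E)-4,8-dimethylnona-3,7-dien-1-yl.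
- Check of the structures: 3 and 6 as drawn are consistent with the target and no correction is needed. Arm A is 3R and arm B is 3S, opposite descriptors for the same substituent set, so the handedness of the two enantio-determining reagents is chosen independently.
- Assumption: the sense of induction of the (4S,5S)-bromoborane in step 2 and of the chiral carbene–copper catalyst in step 4 is taken as written. Should a first run give the mirror-image arm, the enantiomeric reagent or ligand, equally available, is used and nothing else changes.
- Design change on the ring A side: a free 2,6-difluorobenzaldehyde would not tolerate the alkoxide base and aryl-copper intermediates of the allylic arylation, and an acetal would cost two steps. The arylation is therefore run on a 3,5-difluorophenyl boronate and the formyl group is introduced afterwards.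
- The precursor 3 is kept as the free mono-ether with no spectator group, because the free b1 hydroxyl is the anchor for boron. It is made in one step from commercial, geometrically pure 2 with an excess of 1.

## Route

Step 1
Reactants: 1 catechol; 2 (2E,6E)-farnesyl bromide
Product: 3 2-{[(2E,6E)-3,7,11-trimethyldodeca-2,6,10-trien-1-yl]oxy}phenol (catechol mono-farnesyl ether)
Conditions: 1 (3 equiv), K2CO3, acetone, reflux, Ar
Reagents that add atoms: none
Why: Williamson ether synthesis by SN2 at the primary allylic carbon of 2; the excess of 1 keeps dialkylation low and is washed out with water. Carbonate in acetone favours O- over C-alkylation and does not touch the 2E geometry.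

Step 2
Reactants: 3 catechol mono-farnesyl ether
Product: 6 (S)-3-nerolidylcatechol [3-[(3S,6E)-3,7,11-trimethyldodeca-1,6,10-trien-3-yl]benzene-1,2-diol], via aryloxyborane chelate 4 (not isolated), via O-boryl nerolidylcatechol 5 (not isolated)
Conditions: (4S,5S)-2-bromo-1,3-bis(4-methylbenzenesulfonyl)-4,5-diphenyl-1,3,2-diazaborolidine (1.5 equiv; from (1S,2S)-TsNHCH(Ph)CH(Ph)NHTs, BBr3, CH2Cl2, rt, then evacuated), Et3N, CH2Cl2, −78 → −45 °C, Ar; then degassed aq. NaH2PO4
Reagents that add atoms: none
Why: Et3N and the bromoborane convert the b1 hydroxyl of 3 into the aryloxyborane 4, whose boron also binds the b2 ether oxygen in a five-membered chelate; the positive charge this places on the ether oxygen lowers the barrier of the [3,3] sigmatropic shift enough for it to run at −45 °C. The shift passes through a six-membered chair transition state (O(b2), C1, C2, C3, b3, b2; no ring is closed), forms the b3–C3 bond with allyl transposition so that C1 becomes the vinyl terminus, and the dienone tautomerises to 5, which the aqueous work-up hydrolyses to 6. The closest known reaction type is the enantioselective aromatic Claisen rearrangement of catechol mono-allyl ethers promoted by a stoichiometric chiral diazaborolidine bromide; the stretch here is the γ,γ-disubstituted terminus that creates a quaternary carbon. The new stereocentre C3 is controlled by the C2-symmetric bis-sulfonamide on boron, whose sulfonyl aryl groups screen one face of the chelated allyl ether, together with the pure 2E geometry of 3, which places the chain equatorial and the methyl group axial in the chair and so ties the exposed alkene face to one configuration (3S with the antipode assumed). Regioselectivity comes from the substrate: the other ortho position of the b2 oxygen is b1, which carries the boron-bound oxygen, so only b3 can accept C3. The step also needs a concerted path and no O–C1 heterolysis; the low temperature, the non-polar solvent and the removal of HBr before 3 is added should secure this and leave the distal alkenes untouched.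

Step 3
Reactants: 7 (2E,6E)-farnesol
Product: 8 diethyl (2E,6E)-farnesyl phosphate
Conditions: ClP(O)(OEt)2, pyridine, CH2Cl2, 0 °C → rt
Reagents that add atoms: diethyl chlorophosphate, CCOP(=O)(Cl)OCC
Why: O-phosphorylation of a primary allylic alcohol; only the O–P bond forms, so the 2E,6E geometry is untouched and the phosphate becomes the leaving group for the copper step.

Step 4
Reactants: 8 diethyl farnesyl phosphate; 9 2-(3,5-difluorophenyl)-5,5-dimethyl-1,3,2-dioxaborinane
Product: 10 1,3-difluoro-5-[(3R,6E)-3,7,11-trimethyldodeca-1,6,10-trien-3-yl]benzene
Conditions: CuCl (5 mol %), chiral hydroxyl-bearing 4,5-diphenylimidazolinium salt (carbene precursor, 5.5 mol %), NaOMe, THF, 30 °C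
Reagents that add atoms: none
Why: copper-catalysed enantioselective allylic substitution (SN2′) of a γ,γ-disubstituted allyl phosphate with an aryl boronate: methoxide activates 9, the aryl group passes to monovalent copper and is delivered to C3 anti to the phosphate, turning C1 into the vinyl terminus. The chiral carbene on copper selects the alkene face (antipode chosen for 3R) and the fixed 2E geometry makes that face choice equal to a choice of configuration.

Step 5
Reactants: 10 1,3-difluoro-5-[(3R)-nerolidyl]benzene
Product: 12 2,6-difluoro-4-[(3R,6E)-3,7,11-trimethyldodeca-1,6,10-trien-3-yl]benzaldehyde, via aryllithium 11 (not isolated)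
Conditions: LiN(iPr)2, THF, −78 °C; DMF, −78 → −40 °C; AcOH, H2O
Reagents that add atoms: N,N-dimethylformamide, CN(C)C=O
Why: directed ortho-lithiation at the C–H between the two fluorines, the most acidic site, followed by formylation with DMF. At −78 °C 11 should not lose LiF, the amide base does not add to the alkenes, and the quaternary centre has no hydrogen to lose.

Step 6
Reactants: 6 (S)-3-nerolidylcatechol; 12 2,6-difluoro-4-[(3R)-nerolidyl]benzaldehyde
Product: 13 2-fluoro-6-{2-hydroxy-3-[(3S)-nerolidyl]phenoxy}-4-[(3R)-nerolidyl]benzaldehyde
Conditions: K2CO3 (1.2 equiv), DMF, 60 °C, Ar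
Reagents that add atoms: none
Why: nucleophilic aromatic substitution through a Meisenheimer adduct at a fluorine ortho to the formyl group; the two fluorines of 12 are equivalent. The b1 hydroxyl of 6 is both the more acidic and the less hindered one (b2 is flanked by the quaternary carbon), so its phenoxide should react, and the first aryloxy group deactivates ring A towards a second substitution. No stereocentre is touched.

Step 7
Reactants: 13 fluoro diaryl ether aldehyde
Product: 14 2-hydroxy-6-{2-hydroxy-3-[(3S)-nerolidyl]phenoxy}-4-[(3R)-nerolidyl]benzaldehyde
Conditions: KOH, DMSO–H2O, 70 °C, Ar; then 1 M HCl to pH 4, 0 °C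
Reagents that add atoms: potassium hydroxide, [K+].[OH-]
Why: second nucleophilic aromatic substitution, by hydroxide at the remaining C–F ortho to the formyl group; fluoride is a far better leaving group than aryloxide in addition–elimination, and the salicylaldehyde phenoxide formed deactivates the ring against further attack.

Step 8
Reactants: 14 salicylaldehyde diaryl ether
Product: 16 3-{2-hydroxy-3-[(3S,6E)-3,7,11-trimethyldodeca-1,6,10-trien-3-yl]phenoxy}-5-[(3R,6E)-3,7,11-trimethyldodeca-1,6,10-trien-3-yl]benzene-1,2-diol (target), via aryl formate 15 (not isolated)
Conditions: 30% aq. H2O2 (1.2 equiv), NaOH, THF–H2O, 0 °C, Ar; Na2S2O3; aq. NaH2PO4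
Reagents that add atoms: hydrogen peroxide, OO
Why: Dakin oxidation: hydroperoxide adds to the formyl group, the aryl group migrates to oxygen assisted by the ortho phenoxide, and the formate 15 is saponified in the same pot. Alkaline peroxide is a nucleophilic oxidant and should leave the isolated alkenes alone; argon, near-stoichiometric peroxide and a reductive quench protect the catechols.

## Compound list

1 | catechol (benzene-1,2-diol) | Oc1ccccc1O | starting material
2 | (2E,6E)-farnesyl bromide [(2E,6E)-1-bromo-3,7,11-trimethyldodeca-2,6,10-triene] | BrC/C=C(\C)CC/C=C(\C)CCC=C(C)C | starting material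
3 | 2-{[(2E,6E)-3,7,11-trimethyldodeca-2,6,10-trien-1-yl]oxy}phenol | Oc1ccccc1OC/C=C(\C)CC/C=C(\C)CCC=C(C)C | intermediate
4 | (4S,5S)-2-{2-[(2E,6E)-farnesyloxy]phenoxy}-1,3-bis(4-methylbenzenesulfonyl)-4,5-diphenyl-1,3,2-diazaborolidine (b2 ether oxygen chelated to boron) | O(C/C=C(\C)CC/C=C(\C)CCC=C(C)C)c1ccccc1OB1N(S(=O)(=O)c2ccc(C)cc2)[C@@H](c2ccccc2)[C@H](c2ccccc2)N1S(=O)(=O)c1ccc(C)cc1 | intermediate (not isolated)
5 | (4S,5S)-2-{2-hydroxy-3-[(3S)-nerolidyl]phenoxy}-1,3-bis(4-methylbenzenesulfonyl)-4,5-diphenyl-1,3,2-diazaborolidine | Oc1c(OB2N(S(=O)(=O)c3ccc(C)cc3)[C@@H](c3ccccc3)[C@H](c3ccccc3)N2S(=O)(=O)c2ccc(C)cc2)cccc1[C@](C)(C=C)CC/C=C(\C)CCC=C(C)C | intermediate (not isolated)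
6 | 3-[(3S,6E)-3,7,11-trimethyldodeca-1,6,10-trien-3-yl]benzene-1,2-diol | Oc1cccc([C@](C)(C=C)CC/C=C(\C)CCC=C(C)C)c1O | intermediate
7 | (2E,6E)-farnesol | OC/C=C(\C)CC/C=C(\C)CCC=C(C)C | starting material
8 | diethyl (2E,6E)-3,7,11-trimethyldodeca-2,6,10-trien-1-yl phosphate | CCOP(=O)(OCC)OC/C=C(\C)CC/C=C(\C)CCC=C(C)C | intermediate
9 | 2-(3,5-difluorophenyl)-5,5-dimethyl-1,3,2-dioxaborinane | CC1(C)COB(OC1)c1cc(F)cc(F)c1 | starting material
10 | 1,3-difluoro-5-[(3R,6E)-3,7,11-trimethyldodeca-1,6,10-trien-3-yl]benzene | Fc1cc(F)cc(c1)[C@@](C)(C=C)CC/C=C(\C)CCC=C(C)C | intermediate
11 | {2,6-difluoro-4-[(3R)-nerolidyl]phenyl}lithium | [Li]c1c(F)cc(cc1F)[C@@](C)(C=C)CC/C=C(\C)CCC=C(C)C | intermediate (not isolated)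
12 | 2,6-difluoro-4-[(3R,6E)-3,7,11-trimethyldodeca-1,6,10-trien-3-yl]benzaldehyde | O=Cc1c(F)cc(cc1F)[C@@](C)(C=C)CC/C=C(\C)CCC=C(C)C | intermediate
13 | 2-fluoro-6-{2-hydroxy-3-[(3S)-nerolidyl]phenoxy}-4-[(3R)-nerolidyl]benzaldehyde | O=Cc1c(F)cc(cc1Oc1cccc(c1O)[C@](C)(C=C)CC/C=C(\C)CCC=C(C)C)[C@@](C)(C=C)CC/C=C(\C)CCC=C(C)C | intermediate
14 | 2-hydroxy-6-{2-hydroxy-3-[(3S)-nerolidyl]phenoxy}-4-[(3R)-nerolidyl]benzaldehyde | O=Cc1c(O)cc(cc1Oc1cccc(c1O)[C@](C)(C=C)CC/C=C(\C)CCC=C(C)C)[C@@](C)(C=C)CC/C=C(\C)CCC=C(C)C | intermediate
15 | 2-hydroxy-6-{2-hydroxy-3-[(3S)-nerolidyl]phenoxy}-4-[(3R)-nerolidyl]phenyl formate | O=COc1c(O)cc(cc1Oc1cccc(c1O)[C@](C)(C=C)CC/C=C(\C)CCC=C(C)C)[C@@](C)(C=C)CC/C=C(\C)CCC=C(C)C | intermediate (not isolated)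
16 | 3-{2-hydroxy-3-[(3S,6E)-3,7,11-trimethyldodeca-1,6,10-trien-3-yl]phenoxy}-5-[(3R,6E)-3,7,11-trimethyldodeca-1,6,10-trien-3-yl]benzene-1,2-diol (CNP0325484.1) | C=C[C@@](C)(CC/C=C(\C)CCC=C(C)C)c1cc(O)c(O)c(Oc2cccc([C@](C)(C=C)CC/C=C(\C)CCC=C(C)C)c2O)c1 | target

## Step count and least certain steps

Total step count: 8. Longest linear sequence: 6 steps (steps 3, 4, 5, 6, 7 and 8, from 7 to 16). The ring B branch is 5 steps (steps 1, 2, 6, 7 and 8).

**Step 2 (key step).** The boron Lewis acid may cause heterolysis of the O–C1 bond, because the γ,γ-dialkyl allyl group is a good cation precursor. The allyl unit would then recombine non-selectively or be captured by the distal alkenes, with loss of enantio- and regiocontrol. The axial methyl group at the terminus may also erode the chair preference and the facial bias and lower the enantioselectivity.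

The fallback forms the b3–C3 bond by the copper-catalysed SN2′ arylation of step 4 in place of a rearrangement. It sets out from 1 and 8 and comes back at 6. Compound 1 would be converted with MOMCl and iPr2NEt into 1,2-bis(methoxymethoxy)benzene F1. Lithiation ortho to a MOM-oxy group (n-BuLi, THF, 0 °C), B(OiPr)3 and then neopentyl glycol would give 2-[2,3-bis(methoxymethoxy)phenyl]-5,5-dimethyl-1,3,2-dioxaborinane F2. F2 and 8 under the conditions of step 4, with the mirror-image carbene precursor, would give 1,2-bis(methoxymethoxy)-3-[(3S)-nerolidyl]benzene F3. Catalytic HCl in MeOH at room temperature under argon would release 6. The ortho substituent on the aryl nucleophile makes this coupling slower than step 4, which is why it is the fallback.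

**Step 4.** Face discrimination at the C2=C3 alkene may be insufficient, because C3 carries two alkyl groups of similar size. The electron-poor aryl group may also transfer slowly from boron to copper, giving protodeboronation and leakage to the linear SN2 product.

The fallback swaps the roles so that the catalyst has to distinguish an aryl from a methyl group and the C3–C4 bond is the one formed. It sets out from 9 and comes back at 10. Suzuki–Miyaura coupling of 9 with (E)-3-iodobut-2-en-1-ol (Pd(PPh3)4, K2CO3, THF–H2O, 60 °C) would give (2E)-3-(3,5-difluorophenyl)but-2-en-1-ol F4. MsCl, Et3N and LiCl would convert it into 1-[(2E)-4-chlorobut-2-en-2-yl]-3,5-difluorobenzene F5. [(3E)-4,8-Dimethylnona-3,7-dien-1-yl]magnesium bromide F6, prepared from the known homogeranyl bromide and Mg in Et2O, would be added to F5 in CH2Cl2 at −78 °C with catalytic copper thiophene-2-carboxylate and a chiral binaphthol-derived phosphoramidite. SN2′ alkylation of this aryl,methyl-substituted allylic chloride would give 10.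

**Step 6.** Arylation may compete at the b2 oxygen, a second molecule of 6 may displace the remaining fluoride, and the catecholate may be degraded oxidatively. A base-induced O-to-O aryl shift (Smiles type) is possible but should favour the less crowded b1 ether.

The fallback differentiates the two oxygens by protection before coupling. It sets out from 6 and comes back at 13. TIPSCl and imidazole in DMF, the most sterically selective electrophile available, would silylate the b1 hydroxyl to give 2-[(3S)-nerolidyl]-6-[tri(propan-2-yl)silyloxy]phenol F7. NaH and MOMCl in THF at 0 °C would give [2-(methoxymethoxy)-3-[(3S)-nerolidyl]phenoxy]tri(propan-2-yl)silane F8. Bu4NF in THF would give 2-(methoxymethoxy)-3-[(3S)-nerolidyl]phenol F9. Substitution on 12 (K2CO3, DMF, 60 °C) would give 2-fluoro-6-{2-(methoxymethoxy)-3-[(3S)-nerolidyl]phenoxy}-4-[(3R)-nerolidyl]benzaldehyde F10. Catalytic HCl in MeOH followed by aqueous work-up would give 13.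

**Step 7.** Hydroxide may attack the formyl group (Cannizzaro disproportionation) or the a5 carbon (cleavage of the diaryl ether) in competition with displacement of fluoride, and the reaction may be slow because the aryloxy group has already lowered the electrophilicity of ring A.

The fallback replaces hydroxide by an alkoxide that releases the phenol by elimination. It sets out from 13 and comes back at 14. 2-(Methylsulfonyl)ethanol and NaH in DMF at 0 °C → rt would displace fluoride to give 2-[2-(methylsulfonyl)ethoxy]-6-{2-hydroxy-3-[(3S)-nerolidyl]phenoxy}-4-[(3R)-nerolidyl]benzaldehyde F11. In the same basic medium F11 would lose methyl vinyl sulfone by E1cB elimination and give 14 after mild acidification.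

## Further compounds

F1 | step 2 | 1,2-bis(methoxymethoxy)benzene | COCOc1ccccc1OCOC
F2 | step 2 | 2-[2,3-bis(methoxymethoxy)phenyl]-5,5-dimethyl-1,3,2-dioxaborinane | COCOc1cccc(B2OCC(C)(C)CO2)c1OCOC
F3 | step 2 | 1,2-bis(methoxymethoxy)-3-[(3S,6E)-3,7,11-trimethyldodeca-1,6,10-trien-3-yl]benzene | COCOc1cccc([C@](C)(C=C)CC/C=C(\C)CCC=C(C)C)c1OCOC
F4 | step 4 | (2E)-3-(3,5-difluorophenyl)but-2-en-1-ol | C/C(=C\CO)c1cc(F)cc(F)c1
F5 | step 4 | 1-[(2E)-4-chlorobut-2-en-2-yl]-3,5-difluorobenzene | C/C(=C\CCl)c1cc(F)cc(F)c1
F6 | step 4 | [(3E)-4,8-dimethylnona-3,7-dien-1-yl]magnesium bromide | Br[Mg]CC/C=C(\C)CCC=C(C)C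
F7 | step 6 | 2-[(3S,6E)-3,7,11-trimethyldodeca-1,6,10-trien-3-yl]-6-[tri(propan-2-yl)silyloxy]phenol | CC(C)[Si](Oc1cccc([C@](C)(C=C)CC/C=C(\C)CCC=C(C)C)c1O)(C(C)C)C(C)C
F8 | step 6 | [2-(methoxymethoxy)-3-[(3S,6E)-3,7,11-trimethyldodeca-1,6,10-trien-3-yl]phenoxy]tri(propan-2-yl)silane | CC(C)[Si](Oc1cccc([C@](C)(C=C)CC/C=C(\C)CCC=C(C)C)c1OCOC)(C(C)C)C(C)C
F9 | step 6 | 2-(methoxymethoxy)-3-[(3S,6E)-3,7,11-trimethyldodeca-1,6,10-trien-3-yl]phenol | Oc1cccc([C@](C)(C=C)CC/C=C(\C)CCC=C(C)C)c1OCOC
F10 | step 6 | 2-fluoro-6-{2-(methoxymethoxy)-3-[(3S)-nerolidyl]phenoxy}-4-[(3R)-nerolidyl]benzaldehyde | O=Cc1c(F)cc(cc1Oc1cccc(c1OCOC)[C@](C)(C=C)CC/C=C(\C)CCC=C(C)C)[C@@](C)(C=C)CC/C=C(\C)CCC=C(C)C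
F11 | step 7 | 2-[2-(methylsulfonyl)ethoxy]-6-{2-hydroxy-3-[(3S)-nerolidyl]phenoxy}-4-[(3R)-nerolidyl]benzaldehyde | CS(=O)(=O)CCOc1cc(cc(Oc2cccc(c2O)[C@](C)(C=C)CC/C=C(\C)CCC=C(C)C)c1C=O)[C@@](C)(C=C)CC/C=C(\C)CCC=C(C)C
A1 | alternative 1 | (3R)-3-[(3E)-4,8-dimethylnona-3,7-dien-1-yl]-3-methyl-7-[tri(propan-2-yl)silyloxy]-1-benzofuran-2(3H)-one | C[C@]1(CC/C=C(\C)CCC=C(C)C)C(=O)Oc2c(O[Si](C(C)C)(C(C)C)C(C)C)cccc21
A2 | alternative 1 | rac-3-methyl-7-[tri(propan-2-yl)silyloxy]-1-benzofuran-2(3H)-one | CC1C(=O)Oc2c(O[Si](C(C)C)(C(C)C)C(C)C)cccc21
A3 | alternative 1 | homogeranyl iodide [(3E)-1-iodo-4,8-dimethylnona-3,7-diene] | ICC/C=C(\C)CCC=C(C)C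
A4 | alternative 2 | a3,b2-bis(methoxymethyl) ether of 16 (a4 hydroxyl free) | C=C[C@@](C)(CC/C=C(\C)CCC=C(C)C)c1cc(OCOC)c(O)c(Oc2cccc([C@](C)(C=C)CC/C=C(\C)CCC=C(C)C)c2OCOC)c1
A5 | alternative 2 | 1,3-bis(dimethylamino)-2-[(3R)-nerolidyl]trimethinium hexafluorophosphate | CN(C)C=C(C=[N+](C)C)[C@@](C)(C=C)CC/C=C(\C)CCC=C(C)C.F[P-](F)(F)(F)(F)F
A6 | alternative 2 | 1-(methoxymethoxy)-3-{2-(methoxymethoxy)-3-[(3S)-nerolidyl]phenoxy}propan-2-one | COCOCC(=O)COc1cccc([C@](C)(C=C)CC/C=C(\C)CCC=C(C)C)c1OCOC
A7 | alternative 3 | tertiary benzylic pinacol boronate of the tris(methoxymethyl) diaryl ether (boron at C3 of arm A in place of vinyl) | CC1(C)OB(OC1(C)C)[C@@](C)(CC/C=C(\C)CCC=C(C)C)c1cc(OCOC)c(OCOC)c(Oc2cccc([C@](C)(C=C)CC/C=C(\C)CCC=C(C)C)c2OCOC)c1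
A8 | alternative 3 | (1R)-1-aryl-ethyl N,N-diisopropylcarbamate of the tris(methoxymethyl) diaryl ether | CC(C)N(C(C)C)C(=O)O[C@H](C)c1cc(OCOC)c(OCOC)c(Oc2cccc([C@](C)(C=C)CC/C=C(\C)CCC=C(C)C)c2OCOC)c1
A9 | alternative 3 | homogeranyl pinacol boronate | CC1(C)OB(CC/C=C(\C)CCC=C(C)C)OC1(C)C
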